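**Retrosynthetic overview**

1. Locants used here: C1 = C(CH3)= ; C2 = alkene carbon in the cyclopentane; C3, C4 = CH2; C5 = CH(CH3); C6 = CH at the 5/8 fusion; C7 = CHOH; C8 = C(CH3) at the 8/6 fusion; C9, C10 = CH2; C11 = angular C(CH3); C12, C13 = CH2; C14 = C(CH3)2; C15 = CH2; C16 = CH at the 6/6 fusion; C17 = CH at the 6/8 fusion; C18, C19 = CH2 of the eight-membered ring.
2. Target ⇐ C7 ketone 22 (dissolving-metal reduction) ⇐ dienone 20 (1,6-reduction places the alkene at C1=C2 and sets C6) ⇐ ketone 19 ⇐ cycloadduct 17 (C8 methylation through its silyl enol ether).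
3. Key disconnection: C2–C6 and C17–C18 together, by nickel-catalysed intramolecular [4+4] cycloaddition of bis-diene 16. The enabling feature is that the eight-membered ring (C1, C2, C6, C7, C8, C17, C18, C19) consists of two four-carbon units, C18–C19–C1–C2 and C6–C7–C8–C17, that meet only at these two bonds, while the cyclopentane carbons C3–C4–C5 form a three-atom tether from C2 to C6.
4. 16 ⇐ enone 15 ⇐ Nozaki–Hiyama–Kishi union of trans-decalin alkenyl triflate 7 (deracemising Michael addition, Robinson annulation, Birch reduction/triflation) with dienal 13 (from (S)-citronellal, which supplies C5).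
5. Ring order: ring C is bought, ring B comes from the Robinson annulation, and the cyclopentane and the cyclooctadiene are closed together in the key step.

Key step: step 12

Remark: α is the face of the decalin opposite the C11 methyl (H-16 is α), β is the face of that methyl. Compounds 17–19 are carried as mixtures at C2 and C6, and their SMILES leave these two centres open; both are cleared in step 14 and C6 is set in step 15.

**Route**

Step 1
Reactants: 1 3,3-dimethylcyclohexan-1-one
Product: 2 2,5,5-trimethylcyclohexan-1-one (racemic)
Conditions: LDA, THF, −78 °C; MeI, −78 to 0 °C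
Reagents that add atoms: iodomethane, CI
Why: Kinetic enolate alkylation, in which LDA removes a proton from the α-methylene remote from the gem-dimethyl group (the other one is neopentylic); the new centre is racemic and is cleared in step 2.

Step 2
Reactants: 2 2,5,5-trimethylcyclohexan-1-one
Product: 4 (S)-2,5,5-trimethyl-2-(3-oxobutyl)cyclohexan-1-one, via imine 3 (not isolated)
Conditions: (R)-1-phenylethylamine, TsOH (cat.), toluene, reflux (Dean–Stark); methyl vinyl ketone, THF, rt; 10% aq. AcOH, rt
Reagents that add atoms: methyl vinyl ketone, CC(=O)C=C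
Why: Deracemising Michael addition of a chiral imine, in which the more substituted secondary enamine tautomer adds to the enone through a compact aza-ene-like transition state on the face away from the phenyl group, so both enantiomers of 2 should converge on the (S)-quaternary centre (future C11).

Step 3
Reactants: 4 (S)-2,5,5-trimethyl-2-(3-oxobutyl)cyclohexan-1-one
Product: 5 (S)-4a,7,7-trimethyl-4,4a,5,6,7,8-hexahydronaphthalen-2(3H)-one
Conditions: NaOMe, MeOH, rt to 60 °C
Reagents that add atoms: none
Why: Intramolecular aldol condensation (second stage of a Robinson annulation) of the methyl ketone onto the ring ketone should give the conjugated octalone without forming a stereocentre.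

Step 4
Reactants: 5 (S)-4a,7,7-trimethyl-4,4a,5,6,7,8-hexahydronaphthalen-2(3H)-one
Product: 7 trans-fused decalin alkenyl triflate, via lithium enolate 6 (not isolated)
Conditions: Li, NH3(l)/THF, t-BuOH (1 equiv), −78 °C; isoprene; NH3 removed; PhNTf2, THF, 0 °C to rt
Reagents that add atoms: N-phenylbis(trifluoromethanesulfonimide), O=S(=O)(N(c1ccccc1)S(=O)(=O)C(F)(F)F)C(F)(F)F
Why: Birch reduction of the enone with regiospecific enolate trapping, in which axial protonation at the β-carbon (future C16) anti to the angular methyl should give the trans ring fusion and O-triflation fixes the double bond toward C17.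

Step 5
Reactants: 8 (S)-citronellal
Product: 9 2-[(S)-2,6-dimethylhept-5-en-1-yl]-1,3-dioxolane
Conditions: ethylene glycol, PPTS (cat.), benzene, reflux (Dean–Stark)
Reagents that add atoms: ethylene glycol, OCCO
Why: Acetalisation protects the aldehyde against the oxidant and the ylide of the next two steps and leaves the methyl-bearing stereocentre (future C5) untouched.

Step 6
Reactants: 9 2-[(S)-2,6-dimethylhept-5-en-1-yl]-1,3-dioxolane
Product: 11 (2E,6S)-7-(1,3-dioxolan-2-yl)-2,6-dimethylhept-2-enal, via allylic alcohol 10 (not isolated)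
Conditions: SeO2 (cat.), t-BuOOH, salicylic acid (cat.), CH2Cl2, rt; then MnO2, CH2Cl2, rt
Reagents that add atoms: tert-butyl hydroperoxide, CC(C)(C)OO
Why: Selenium dioxide allylic oxidation (ene reaction, then [2,3]-shift) should attack only the (E)-methyl group of the trisubstituted alkene, and MnO2 takes the (E)-allylic alcohol to the (E)-enal.

Step 7
Reactants: 11 (2E,6S)-7-(1,3-dioxolan-2-yl)-2,6-dimethylhept-2-enal
Product: 12 2-[(2S,5E)-2,6-dimethylocta-5,7-dien-1-yl]-1,3-dioxolane
Conditions: Ph3PCH3Br, KOt-Bu, THF, 0 °C to rt
Reagents that add atoms: methyltriphenylphosphonium bromide, C[P+](c1ccccc1)(c1ccccc1)c1ccccc1.[Br-]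
Why: Wittig methylenation of the enal should give the terminal 1,3-diene with the trisubstituted alkene geometry carried over.

Step 8
Reactants: 12 2-[(2S,5E)-2,6-dimethylocta-5,7-dien-1-yl]-1,3-dioxolane
Product: 13 (3S,6E)-3,7-dimethylnona-6,8-dienal
Conditions: PPTS (cat.), acetone/H2O, 50 °C
Reagents that add atoms: water, O
Why: Mild acetal hydrolysis should release the aldehyde without protonating the diene.

Step 9
Reactants: 7 trans-fused decalin alkenyl triflate; 13 (3S,6E)-3,7-dimethylnona-6,8-dienal
Product: 14 allylic alcohol (both C7 epimers)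
Conditions: CrCl2 (4 equiv), NiCl2 (1 mol %), DMF, rt
Reagents that add atoms: none
Why: Nozaki–Hiyama–Kishi coupling, in which the alkenylchromium species formed from the triflate adds only to the aldehyde; the C7 carbinol centre is not controlled and is removed in step 10.

Step 10
Reactants: 14 allylic alcohol (both C7 epimers)
Product: 15 cross-conjugated precursor enone (C7 ketone, C8=C17 in ring B)
Conditions: Dess–Martin periodinane, NaHCO3, CH2Cl2, 0 °C to rt
Reagents that add atoms: none
Why: Dess–Martin oxidation of the allylic alcohol should give the enone without touching the diene.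

Step 11
Reactants: 15 enone
Product: 16 (Z)-2-silyloxy diene (bis-diene)
Conditions: TBSOTf, Et3N, CH2Cl2, −78 to 0 °C
Reagents that add atoms: tert-butyldimethylsilyl trifluoromethanesulfonate, CC(C)(C)[Si](C)(C)OS(=O)(=O)C(F)(F)F
Why: Soft enolisation removes a proton from the α′-methylene (C6) and silylates on oxygen, which should give the cross-conjugated C6=C7(OTBS)–C8=C17 diene; its enol ether geometry is not critical.

Step 12
Reactants: 16 (Z)-2-silyloxy diene (bis-diene)
Product: 17 [4+4] cycloadduct (5/8/6/6 tetracycle; C19=C1 and C7(OTBS)=C8 double bonds)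
Conditions: Ni(cod)2 (15 mol %), PPh3 (45 mol %), toluene, 60 °C
Reagents that add atoms: none
Why: Zerovalent nickel binds both 1,3-dienes, oxidative coupling of the two tethered termini makes the C2–C6 bond and a bis(η3-allyl)nickel, and allyl–allyl reductive elimination makes the C17–C18 bond and releases the cis,cis-cycloocta-1,5-diene. The closest known reaction is the Ni(cod)2/PPh3-catalysed intramolecular [4+4] cycloaddition of 1,3-dienes joined by a three-atom tether, which gives bicyclo[6.3.0]undecadienes. The cyclopentane closes in the metal-templated oxidative coupling (ring size fixed by the C3–C4–C5 tether) and the cyclooctadiene closes in the reductive elimination. C17 is controlled by the axial C11 methyl, which should keep nickel and the incoming C18 on the α-face of ring B so that H-17 ends up β and trans to H-16; C2 and C6 are set by the tether (cis fusion expected) but need no control because both are cleared in step 14 and C6 is set again in step 15. The step needs [4+4] rather than [4+2] or [2+2] periselectivity, which the three-atom tether, the s-cis-accessible diene units and phosphine-ligated nickel should secure, and α-face selectivity at C17, which the angular methyl should secure. The silyl dienol ether keeps C7 at the ketone level and leaves a regiodefined enol ether at C7=C8 for the next step.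

Step 13
Reactants: 17 [4+4] cycloadduct
Product: 19 8α-methyl C7 ketone, via lithium enolate 18 (not isolated)
Conditions: MeLi, THF, 0 °C to rt; then DMPU, MeI, −78 to 0 °C
Reagents that add atoms: iodomethane, CI
Why: MeLi cleaves the Si–O bond to the single regiodefined lithium enolate, whose C-methylation (enolate alkylation) makes the C8 quaternary centre; the methyl is expected to enter axially on the α-face of ring B, anti to the C11 methyl, which would give the trans 6/8 fusion (CH3-8 trans to H-17).

Step 14
Reactants: 19 8α-methyl C7 ketone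
Product: 20 linear dienone (C7=O conjugated with C6=C2 and C1=C19)
Conditions: IBX (2.5 equiv), DMSO, 75 °C
Reagents that add atoms: none
Why: IBX dehydrogenation of the ketone, which can enolise only toward C6 because C8 is quaternary, should remove the allylic H-2 to give the conjugated dienone, so all C2/C6 isomers of 19 converge on one compound.

Step 15
Reactants: 20 linear dienone
Product: 22 β,γ-unsaturated C7 ketone, via lithium dienolate 21 (not isolated)
Conditions: Li (2.5 equiv), NH3(l)/THF, t-BuOH (1 equiv), −78 °C; solid NH4Cl
Reagents that add atoms: none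
Why: Birch-type 1,6-reduction of the dienone (protonation at the δ-carbon C19) gives the dienolate, and kinetic α-protonation at C6 on the outer face of the eight-membered ring, anti to the C5 methyl, should give the C1=C2 alkene with H-6 trans to CH3-5.

Step 16
Reactants: 22 β,γ-unsaturated C7 ketone
Product: 23 target alcohol
Conditions: Li (4 equiv), NH3(l)/THF, MeOH, −78 °C
Reagents that add atoms: none
Why: Dissolving-metal ketone reduction under product-stability control should give the more stable carbinol, with OH on the outer face of the eight-membered ring (cis to H-6, trans to CH3-8) and H-7 pointing into the ring; the isolated tetrasubstituted alkene is inert.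

**Compound list**

1 | 3,3-dimethylcyclohexan-1-one | CC1(C)CCCC(=O)C1 | starting material
2 | 2,5,5-trimethylcyclohexan-1-one (racemic) | CC1CCC(C)(C)CC1=O | intermediate
3 | N-[(R)-1-phenylethyl]imine of 2 | CC1CCC(C)(C)CC1=N[C@H](C)c1ccccc1 | intermediate (formed in the flask, not isolated)
4 | (S)-2,5,5-trimethyl-2-(3-oxobutyl)cyclohexan-1-one | CC(=O)CC[C@]1(C)CCC(C)(C)CC1=O | intermediate
5 | (S)-4a,7,7-trimethyl-4,4a,5,6,7,8-hexahydronaphthalen-2(3H)-one | O=C1CC[C@]2(C)CCC(C)(C)CC2=C1 | intermediate
6 | lithium enolate of the trans-decalone (lithium trans-4a,7,7-trimethyl-3,4,4a,5,6,7,8,8a-octahydronaphthalen-2-olate) | [Li]OC1=C[C@@H]2CC(C)(C)CC[C@@]2(C)CC1 | intermediate (formed in the flask, not isolated)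
7 | trans-4a,7,7-trimethyl-3,4,4a,5,6,7,8,8a-octahydronaphthalen-2-yl trifluoromethanesulfonate (4a-CH3 and 8a-H trans) | O=S(=O)(OC1=C[C@@H]2CC(C)(C)CC[C@@]2(C)CC1)C(F)(F)F | intermediate
8 | (S)-citronellal, (S)-3,7-dimethyloct-6-enal | C[C@@H](CCC=C(C)C)CC=O | starting material
9 | 2-[(S)-2,6-dimethylhept-5-en-1-yl]-1,3-dioxolane | C[C@@H](CCC=C(C)C)CC1OCCO1 | intermediate
10 | (2E,6S)-7-(1,3-dioxolan-2-yl)-2,6-dimethylhept-2-en-1-ol | OC/C(C)=C/CC[C@H](C)CC1OCCO1 | intermediate (formed in the flask, not isolated)
11 | (2E,6S)-7-(1,3-dioxolan-2-yl)-2,6-dimethylhept-2-enal | O=C/C(C)=C/CC[C@H](C)CC1OCCO1 | intermediate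
12 | 2-[(2S,5E)-2,6-dimethylocta-5,7-dien-1-yl]-1,3-dioxolane | C=C/C(C)=C/CC[C@H](C)CC1OCCO1 | intermediate
13 | (3S,6E)-3,7-dimethylnona-6,8-dienal | C=C/C(C)=C/CC[C@H](C)CC=O | intermediate
14 | (3S,6E)-1-(trans-4a,7,7-trimethyl-3,4,4a,5,6,7,8,8a-octahydronaphthalen-2-yl)-3,7-dimethylnona-6,8-dien-1-ol, both carbinol epimers | C=C/C(C)=C/CC[C@H](C)CC(O)C1=C[C@@H]2CC(C)(C)CC[C@@]2(C)CC1 | intermediate
15 | (3S,6E)-1-(trans-4a,7,7-trimethyl-3,4,4a,5,6,7,8,8a-octahydronaphthalen-2-yl)-3,7-dimethylnona-6,8-dien-1-one | C=C/C(C)=C/CC[C@H](C)CC(=O)C1=C[C@@H]2CC(C)(C)CC[C@@]2(C)CC1 | intermediate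
16 | (1Z,3S,6E)-1-(tert-butyldimethylsilyloxy)-1-(trans-4a,7,7-trimethyl-3,4,4a,5,6,7,8,8a-octahydronaphthalen-2-yl)-3,7-dimethylnona-1,6,8-triene | C=C/C(C)=C/CC[C@H](C)/C=C(\O[Si](C)(C)C(C)(C)C)C1=C[C@@H]2CC(C)(C)CC[C@@]2(C)CC1 | intermediate
17 | 5/8/6/6 tetracyclic cycloadduct: C19=C1(CH3) alkene, C7(OTBS)=C8 enol ether, H-17 β (trans to H-16), C2/C6 mixture | CC1=CC[C@H]2[C@@H]3CC(C)(C)CC[C@@]3(C)CCC2=C(O[Si](C)(C)C(C)(C)C)C2[C@@H](C)CCC12 | intermediate
18 | lithium C7=C8 enolate derived from 17 | CC1=CC[C@H]2[C@@H]3CC(C)(C)CC[C@@]3(C)CCC2=C(O[Li])C2[C@@H](C)CCC12 | intermediate (formed in the flask, not isolated)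
19 | tetracyclic C7 ketone with 8α-methyl (trans to H-17), C19=C1 alkene, C2/C6 mixture | CC1=CC[C@H]2[C@@H]3CC(C)(C)CC[C@@]3(C)CC[C@]2(C)C(=O)C2[C@@H](C)CCC12 | intermediate
20 | tetracyclic dienone: C7=O conjugated with C6=C2 and C1=C19 | CC1=CC[C@H]2[C@@H]3CC(C)(C)CC[C@@]3(C)CC[C@]2(C)C(=O)C2=C1CC[C@@H]2C | intermediate
21 | lithium dienolate (O–C7=C6, C2=C1) | C/C1=C2\CC[C@H](C)C2=C(O[Li])[C@@]2(C)CC[C@]3(C)CCC(C)(C)C[C@H]3[C@@H]2CC1 | intermediate (formed in the flask, not isolated)
22 | tetracyclic β,γ-unsaturated ketone: C7=O, C1=C2 alkene, H-6 trans to CH3-5 | C/C1=C2\CC[C@H](C)[C@@H]2C(=O)[C@@]2(C)CC[C@]3(C)CCC(C)(C)C[C@H]3[C@@H]2CC1 | intermediate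
23 | CNP0399382.1, the C7 alcohol | C/C1=C2\CC[C@H](C)[C@@H]2[C@@H](O)[C@@]2(C)CC[C@]3(C)CCC(C)(C)C[C@H]3[C@@H]2CC1 | target

**Step count and risks**

Total step count: 16. Longest linear sequence: 12 steps (steps 1–4 then 9–16; the citronellal branch, steps 5–8 then 9–16, is equally long).

The three steps most likely to fail:

Step 12. The distal diene terminus C17 is a hindered, ring-embedded trisubstituted carbon, so the nickel catalyst may divert into [4+2] or [2+2] modes or diene oligomerisation, or the facial selectivity at C17 may be poor. The fallback sets out from 16 and comes back at 17. Visible-light triplet sensitisation ([Ir(dF(CF3)ppy)2(dtbbpy)]PF6, blue light, acetone) should effect intramolecular [2+2] photocycloaddition between the C1=C2 alkene of the 1,3-diene and the enol ether C6=C7 alkene, giving the 1,2-divinylcyclobutane F1. Thermal Cope rearrangement of F1 (toluene, 110–140 °C) then breaks the C1–C7 bond, forms C17–C18 and should deliver 17.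

Step 13. The facial selectivity of the angular methylation may be poor or reversed, because the tub-shaped cyclooctadiene lies on the α-face and the electrophile may prefer to enter anti to the C17–C18 bond; this would give the cis-fused C8 epimer. The fallback sets out from 17 and comes back at 19. The MeLi/MeI alkylation is run without regard to its facial outcome, and the C8-epimeric ketone F2 is then epimerised photochemically (λ about 310 nm, benzene). This is a Norrish type 1 α-cleavage of the C7–C8 bond to an acyl/tertiary-alkyl radical pair followed by recombination, as known for α-quaternary cycloalkanones; 19 is separated and F2 is recycled. C6 scrambles as well, which does not matter.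

Step 15. The twisted cyclooctadienone may lose regiocontrol in the electron-transfer reduction (1,4- instead of 1,6-addition), the ketone may be over-reduced, or the β,γ-enone may slip into conjugation on work-up. The fallback sets out from 20 and comes back at 22. Conjugate 1,6-hydride delivery to the less hindered δ-carbon with Stryker's reagent [(Ph3P)CuH]6 in the presence of Me3SiCl should trap the dienolate as the trimethylsilyl dienol ether F3. Buffered protodesilylation of F3 (AcOH, THF/H2O, −40 °C) then protonates C6 kinetically and should give 22.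

**Further compounds**

F1 | step 12 | 1,2-divinylcyclobutane photoadduct: bicyclo[3.2.0]heptane with C2–C6 and C1–C7 bonds, vinyl and CH3 on C1, OTBS and the decalinyl group on C7 | C=CC1(C)C2CC[C@H](C)C2C1(O[Si](C)(C)C(C)(C)C)C1=C[C@@H]2CC(C)(C)CC[C@@]2(C)CC1
F2 | step 13 | C8 epimer of 19 (8β-methyl, cis 6/8 fusion) | CC1=CC[C@H]2[C@@H]3CC(C)(C)CC[C@@]3(C)CC[C@@]2(C)C(=O)C2[C@@H](C)CCC12
F3 | step 15 | trimethylsilyl dienol ether of 22 (Me3SiO–C7=C6, C2=C1) | C/C1=C2\CC[C@H](C)C2=C(O[Si](C)(C)C)[C@@]2(C)CC[C@]3(C)CCC(C)(C)C[C@H]3[C@@H]2CC1
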